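Two questions stand here, the row of end values and how it runs:

- [product] at the end for delta, epsilon, gamma, eta, zeta, in this order
- how the row runs (hardly changes / rises all the way / rises, then falls / falls all the way / falls, then rises)

| setting | south-east | north-west | delta | epsilon | gamma | eta | zeta |
|---|---|---|---|---|---|---|---|
| starting material | 0.040 M | 0.040 M | 0.040 M | 0.060 M | 0.10 M | 0.15 M | 0.25 M |
| enzyme | 26 µM | 34 µM | 17 µM | 17 µM | 17 µM | 17 µM | 17 µM |
| remark | run made earlier | run made earlier |  |  |  |  |  |
| time |  |  | 6.0 h | 6.0 h | 6.0 h | 6.0 h | 6.0 h |

| run | time / min | product / % | starting material / % |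
|---|---|---|---|
| south-east | 12.0 | 6 | 95 |
| south-east | 30.0 | 9 | 90 |
| south-east | 60.0 | 22 | 78 |
| south-east | 90.0 | 32 | 76 |
| south-east | 120 | 40 | 66 |
| north-west | 25.0 | 13 | 88 |
| north-west | 50.0 | 20 | 79 |
| north-west | 80.0 | 31 | 67 |
| north-west | 90.0 | 37 | 67 |
| north-west | 120 | 44 | 58 |

(readings scatter by 2 percentage points)

- what was read earlier has a scatter of 2 percentage points, one standard deviation
- "hardly changes" means that all values lie within two and a half points (for a concentration: within two and a half percent of the largest)

The enzyme is the reagent charged in the smaller amount, 17 µM in delta against 0.040 M of starting material. In my balance I count it as unchanged at its charge, so I divide the natural log of charged over remaining starting material by enzyme and by time, taking the remaining part as the charge minus the product. The south-east run, with 40% product at 120 min, gives 9820 L mol⁻¹ h⁻¹, and the north-west run, with 44% at 120 min, gives 8530 L mol⁻¹ h⁻¹. These readings carry a scatter of 2 percentage points. Their mean, 9180 L mol⁻¹ h⁻¹, is my clearing constant.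

Multiplied by 17 µM, it gives delta a pseudo-first-order constant of 0.156 h⁻¹. So by my reckoning the product curve of delta starts with a slope of 0.00624 M h⁻¹ and bends steadily. By the same reckoning it crosses the starting-material curve, at half of the charge, at 4.44 h. That lies before 6.0 h, and at 6.0 h I reckon 0.0243 M of product, on a curve running toward the level of the charge, 0.040 M. The constant was read at 0.040 M, so I commit it to delta and to no other charge.

The forecast gives 0.025 M, 0.034 M, 0.046 M, 0.054 M and 0.062 M, a row that rises all the way: “Product rises, flattening toward saturation.” Its delta is about the same as mine.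

The flask gives 0.0220 M, 0.0279 M, 0.0307 M, 0.0276 M and 0.0206 M, so the row rises, then falls, turning at 0.094 M of starting material.

    starting material + enzyme → product + enzyme, rate k1*[starting material]*[enzyme]/(1 + ([starting material]/Km1) + ([starting material]/Ksi1)^2) (0.0872 M, 0.0766 M, k = 14000 L mol⁻¹ h⁻¹)
    enzyme → spent catalyst (k = 0.0712 h⁻¹)

Delta ends with 44.9% of its starting material, with 65.2% of its enzyme still enzyme and 34.8% turned to spent catalyst, and its clearing constant is 7850 L mol⁻¹ h⁻¹ against my 9180 L mol⁻¹ h⁻¹. Zeta, with 8.23% product, gives 842 L mol⁻¹ h⁻¹, so my constant is ten times its value. The term in [starting material] below the line of the rate law and the time given act together in holding zeta down: without that term zeta ends at 0.0718 M instead of 0.0206 M, and after 60.0 h it stands at 0.0617 M.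

All runs are calculated on assumed constants; scatter was added.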